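The seven-membered ring C1–C2–C3–C4–C9–C10–C11 and the cyclobutane C4–C5–C10–C9 are both closed in one flask onto a preformed ring A. Ring-closing metathesis first joins C1 to C2. This ties C3 to C11 and makes C4 a ring atom, so a C4 radical, released from either epimer of a thiocarbonate, can only add across the ring to C9, the terminus of a silyloxy-diene in ring A. The precursor is a monocyclic cyclohexadiene carrying two cis, vinyl-terminated chains at C5 and C10; its stereocentres come from an auxiliary-controlled Diels–Alder reaction. The step exploits the cis-1,3 bridging of the cyclobutane by C3 and C11.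

Key step: step 12

Atom labels used throughout (own convention, taken from the target): C1 = CH–O-angeloyl, C2 = CH–OH, C3 = CMe2, C4 = cyclobutane CH bonded to C3, C5 = cyclobutane CH bonded to the ketone carbon C6, C7 = enone CH, C8 = enone C–CH3, C9 = cyclobutane CH bonded to C8, C10 = quaternary C–CH3, C11 = CH–O-2-methylbutanoyl; ring A = C5–C6–C7–C8–C9–C10.

Assumption: compounds 1, 2, 4, 7, 9, 12 and 25 are taken as commercially available. The acyl group in the target is (R)-2-methylbutanoyl and the enoate is angelate (Z), as read from the given structure.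

Step 1
Reactants: 1 5-hydroxy-4-methylfuran-2(5H)-one; 2 (1R,2S,5R)-(−)-menthol
Product: 3 (5R)-5-[(1R,2S,5R)-menthyloxy]-4-methylfuran-2(5H)-one
Conditions: CSA (cat.), PhH, reflux, Dean–Stark; crystallisation from hexane
Reagents that add atoms: none
Why: Acid-catalysed acetalisation of the lactol gives both acetal epimers, which interconvert under the acid, so crystallisation of the less soluble (5R) diastereomer should funnel the mixture into one configuration (crystallisation-induced epimerisation).

Step 2
Reactants: 4 3-methylbut-2-enal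
Product: 5 (E)-triisopropyl[(3-methylbuta-1,3-dien-1-yl)oxy]silane
Conditions: TIPSOTf, Et3N, Et2O, 0 °C to rt
Reagents that add atoms: triisopropylsilyl triflate CC(C)[Si](OS(=O)(=O)C(F)(F)F)(C(C)C)C(C)C
Why: Soft enolisation (O-silylation, then γ-deprotonation) of the enal should give the extended dienol silyl ether with the (E)-enol ether geometry.

Step 3
Reactants: 3 (5R)-menthyloxy butenolide; 5 silyloxy diene
Product: 6 cis-fused lactone acetal, 3-(menthyloxy)-3a,5-dimethyl-7-(triisopropylsilyloxy)-3a,4,7,7a-tetrahydroisobenzofuran-1(3H)-one (C5–H and C10–CH3 cis at the ring fusion, menthyloxy on the face opposite ring A, silyloxy cis to the lactone carbonyl)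
Conditions: PhMe, BHT (cat.), sealed tube, 140 °C
Reagents that add atoms: none
Why: Diels–Alder reaction in which the 1-silyloxy and 3-methyl groups of the diene direct C9 to the β-carbon C10 and C6 to the α-carbon C5, suprafacial addition gives the cis fusion with the quaternary C10, attack anti to the menthyloxy group fixes C5 and C10 absolutely, and endo addition sets C6, which is oxidised later.

Step 4
Reactants: 6 lactone acetal; 7 3-methylbut-2-enylmagnesium chloride
Product: 8 hemiketal of 6 bearing a 2-methylbut-3-en-2-yl group and OH at C4 (both C4 anomers)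
Conditions: THF, −78 °C; aq. NH4Cl
Reagents that add atoms: none
Why: γ-Selective (allyl-inversion) addition of the prenyl Grignard reagent to the lactone carbonyl installs C3 as the 1,1-dimethylallyl quaternary carbon and should stop at the magnesium hemiketal at low temperature.

Step 5
Reactants: 8 hemiketal; 9 vinylmagnesium bromide
Product: 11 1-{6-[(1R)-1-hydroxyprop-2-enyl]-4,6-dimethyl-2-(triisopropylsilyloxy)cyclohex-3-enyl}-2,2-dimethylbut-3-en-1-one, via keto aldehyde 10 (not isolated)
Conditions: vinylMgBr (3.5 equiv), THF, −78 to 0 °C; aq. NH4Cl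
Reagents that add atoms: none
Why: Deprotonation opens the hemiketal to the hindered C4 ketone and a C11 hemiacetal alkoxide that expels menthoxide, and the freed neopentyl aldehyde takes up the vinyl group under Felkin–Anh control (anti to the C5 branch, passing the methyl group), which sets C11 while the α-quaternary ketone is spared.

Step 6
Reactants: 11 keto allylic alcohol; 12 (R)-2-methylbutanoic acid
Product: 13 C11 (R)-2-methylbutanoate of 11
Conditions: DIC, DMAP (cat.), CH2Cl2, 0 °C to rt
Reagents that add atoms: none
Why: Steglich esterification of the secondary allylic alcohol leaves C11 untouched and is mild enough to keep the α-stereocentre of the acid.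

Step 7
Reactants: 13 keto ester
Product: 14 C4 carbinol of 13 (both C4 epimers)
Conditions: NaBH4, CeCl3·7H2O, MeOH, −20 to 0 °C
Reagents that add atoms: none
Why: Luche-type 1,2-reduction of the hindered ketone spares the ester and the alkenes, and the C4 epimer mixture is acceptable because C4 is later planarised as a radical.

Step 8
Reactants: 14 C4 carbinol
Product: 15 C4 O-phenyl thiocarbonate of 14
Conditions: PhOC(S)Cl, DMAP, MeCN, rt to 40 °C
Reagents that add atoms: O-phenyl chlorothionoformate S=C(Cl)Oc1ccccc1
Why: Thioacylation of the neopentyl-type secondary alcohol gives the Barton–McCombie radical precursor.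

Step 9
Reactants: 15 thiocarbonate silyl ether
Product: 16 C6 allylic alcohol
Conditions: HF·pyridine, THF, 0 °C to rt
Reagents that add atoms: none
Why: Fluoride cleavage of the silyl ether under weakly acidic conditions should spare the thiocarbonate and the ester.

Step 10
Reactants: 16 C6 allylic alcohol
Product: 17 ring A enone (C6=O, C7=C8) bearing the C4 thiocarbonate chain and the C11 ester chain
Conditions: Dess–Martin periodinane, NaHCO3, CH2Cl2, rt
Reagents that add atoms: none
Why: Oxidation of the allylic alcohol gives the enone and removes the C6 stereocentre, so the endo/exo outcome of step 3 is immaterial.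

Step 11
Reactants: 17 enone
Product: 18 tert-butyldimethylsilyl dienol ether of 17 (C6(OTBS)=C7–C8(CH3)=C9)
Conditions: TBSOTf, Et3N, CH2Cl2, −78 to 0 °C
Reagents that add atoms: tert-butyldimethylsilyl triflate CC(C)(C)[Si](C)(C)OS(=O)(=O)C(F)(F)F
Why: Soft enolisation through the O-silylated enone removes a γ-proton at C9 and should give the endocyclic 2-silyloxy-1,3-diene, which makes C9 a radical acceptor without forming a free enolate that could eliminate the β-thiocarbonate.

Step 12
Reactants: 18 silyl dienol ether with two vinyl-terminated chains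
Product: 20 tricyclic silyl enol ether (C1=C2 alkene, C4–C9 bond, C6(OTBS)=C7, C8–H epimers, C11 ester), via cycloheptene 19 (not isolated)
Conditions: second-generation Grubbs catalyst (10 mol %), PhMe (0.005 M), 80 °C; then (TMS)3SiH, AIBN, syringe pump, 90 °C
Reagents that add atoms: none
Why: Ruthenium-alkylidene ring-closing metathesis of the two monosubstituted vinyl groups forms C1=C2 and closes the cycloheptene, after which the tris(trimethylsilyl)silyl radical adds to the thiocarbonyl sulfur and the adduct fragments (Barton–McCombie type) to the C4 radical. The closest known reaction types are ring-closing metathesis and the 4-exo-trig radical cyclisation used for cyclobutanes with stabilised product radicals. The seven-membered ring closes by metathesis of a 1,8-diene and the cyclobutane by transannular 4-exo-trig attack of C4 on C9, the unsubstituted terminus of the silyloxy-diene, giving a silyloxy-allyl radical that is quenched by hydrogen transfer at C8. C4 and C9 are controlled by the ring: the new C1–C2 bond already holds C3 on the C11 side, so only the cis-1,3-bridged cyclobutane can form and both C4 epimers of the thiocarbonate converge, while C8 is returned to sp2 in step 13. The step needs chemoselective metathesis (the trisubstituted diene and the thiocarbonate must stay untouched) and cyclisation faster than reduction of the C4 radical. This is supported by the high dilution, the slow addition of the slow hydrogen donor and the proximity of C4 and C9 in the cis-fused bicycle.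

Step 13
Reactants: 20 tricyclic silyl enol ether
Product: 21 tricyclic enone (C6=O, C7=C8) with C1=C2 alkene and C11 (R)-2-methylbutanoate
Conditions: Pd(OAc)2, MeCN, rt
Reagents that add atoms: none
Why: Saegusa–Ito oxidation converts the silyl enol ether into a palladium enolate, and β-hydride elimination of the C8 hydrogen gives the conjugated enone, the bridgehead positions being unable to eliminate.

Step 14
Reactants: 21 tricyclic enone alkene
Product: 22 cis-1,2-diol (C1–OH and C2–OH both anti to the C11 ester oxygen)
Conditions: OsO4 (cat.), NMO, acetone/H2O, rt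
Reagents that add atoms: osmium tetroxide O=[Os](=O)(=O)=O; N-methylmorpholine N-oxide C[N+]1([O-])CCOCC1; water O
Why: Catalytic dihydroxylation of the only electron-rich alkene (the enone is deactivated) should occur anti to the allylic C11 acyloxy group, the usual sense for osmylation of allylic esters, which sets C2 correctly and gives the C1 epimer of the final diol.

Step 15
Reactants: 22 cis-diol
Product: 23 α-hydroxy ketone (C1=O, C2–OH)
Conditions: TEMPO (cat.), PhI(OAc)2, CH2Cl2, rt
Reagents that add atoms: none
Why: Oxoammonium oxidation is sensitive to steric hindrance and should oxidise the C1 carbinol in preference to the neopentyl C2 carbinol next to the gem-dimethyl group.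

Step 16
Reactants: 23 α-hydroxy ketone
Product: 24 trans-1,2-diol (C1–OH cis to the C11 ester, anti to C2–OH)
Conditions: Me4NBH(OAc)3, MeCN/AcOH, −20 °C
Reagents that add atoms: none
Why: Hydroxyl-directed (Evans–Saksena-type) reduction, in which the C2 hydroxyl binds the acetoxyborohydride and delivers hydride to its own face of the C1 ketone, sets C1 anti to C2–OH and leaves the undirected enone alone.

Step 17
Reactants: 24 trans-diol; 25 angelic anhydride
Product: 26 target compound
Conditions: pyridine, rt to 40 °C
Reagents that add atoms: none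
Why: The C1 hydroxyl, flanked by two oxygenated methines, should be acylated in preference to the neopentyl C2 hydroxyl, and the anhydride without nucleophilic catalyst limits angelate-to-tiglate isomerisation.

Compound list
1 | 5-hydroxy-4-methylfuran-2(5H)-one | CC1=CC(=O)OC1O | starting material
2 | (1R,2S,5R)-(−)-menthol | C[C@@H]1CC[C@H]([C@@H](C1)O)C(C)C | starting material
3 | (5R)-5-[(1R,2S,5R)-menthyloxy]-4-methylfuran-2(5H)-one | CC1=CC(=O)O[C@H]1O[C@@H]2C[C@H](C)CC[C@H]2C(C)C | intermediate
4 | 3-methylbut-2-enal | CC(C)=CC=O | starting material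
5 | (E)-triisopropyl[(3-methylbuta-1,3-dien-1-yl)oxy]silane | C=C(C)/C=C/O[Si](C(C)C)(C(C)C)C(C)C | intermediate
6 | cis-fused lactone acetal (Diels–Alder adduct) | O=C1[C@H]2[C@@H](O[Si](C(C)C)(C(C)C)C(C)C)C=C(C)C[C@@]2(C)[C@H](O[C@@H]3C[C@H](C)CC[C@H]3C(C)C)O1 | intermediate
7 | 3-methylbut-2-enylmagnesium chloride | CC(C)=CC[Mg]Cl | starting material
8 | hemiketal with 2-methylbut-3-en-2-yl group at C4 (C4 anomers) | C=CC(C)(C)C1(O)[C@H]2[C@@H](O[Si](C(C)C)(C(C)C)C(C)C)C=C(C)C[C@@]2(C)[C@H](O[C@@H]3C[C@H](C)CC[C@H]3C(C)C)O1 | intermediate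
9 | vinylmagnesium bromide | C=C[Mg]Br | starting material
10 | keto aldehyde, 6-(2,2-dimethylbut-3-enoyl)-1,3-dimethyl-5-(triisopropylsilyloxy)cyclohex-3-ene-1-carbaldehyde | C=CC(C)(C)C(=O)[C@H]1[C@@H](O[Si](C(C)C)(C(C)C)C(C)C)C=C(C)C[C@@]1(C)C=O | intermediate
11 | keto allylic alcohol with (R)-C11 carbinol | C=CC(C)(C)C(=O)[C@H]1[C@@H](O[Si](C(C)C)(C(C)C)C(C)C)C=C(C)C[C@@]1(C)[C@H](O)C=C | intermediate
12 | (R)-2-methylbutanoic acid | CC[C@@H](C)C(=O)O | starting material
13 | C11 (R)-2-methylbutanoate of 11 | C=CC(C)(C)C(=O)[C@H]1[C@@H](O[Si](C(C)C)(C(C)C)C(C)C)C=C(C)C[C@@]1(C)[C@H](OC(=O)[C@H](C)CC)C=C | intermediate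
14 | C4 carbinol (C4 epimers) | C=CC(C)(C)C(O)[C@H]1[C@@H](O[Si](C(C)C)(C(C)C)C(C)C)C=C(C)C[C@@]1(C)[C@H](OC(=O)[C@H](C)CC)C=C | intermediate
15 | C4 O-phenyl thiocarbonate (C4 epimers) | C=CC(C)(C)C(OC(=S)Oc1ccccc1)[C@H]2[C@@H](O[Si](C(C)C)(C(C)C)C(C)C)C=C(C)C[C@@]2(C)[C@H](OC(=O)[C@H](C)CC)C=C | intermediate
16 | C6 allylic alcohol | C=CC(C)(C)C(OC(=S)Oc1ccccc1)[C@H]2[C@@H](O)C=C(C)C[C@@]2(C)[C@H](OC(=O)[C@H](C)CC)C=C | intermediate
17 | ring A enone | C=CC(C)(C)C(OC(=S)Oc1ccccc1)[C@H]2C(=O)C=C(C)C[C@@]2(C)[C@H](OC(=O)[C@H](C)CC)C=C | intermediate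
18 | TBS dienol ether of 17 | C=CC(C)(C)C(OC(=S)Oc1ccccc1)[C@H]2C(O[Si](C)(C)C(C)(C)C)=CC(C)=C[C@@]2(C)[C@H](OC(=O)[C@H](C)CC)C=C | intermediate
19 | cycloheptene-fused silyloxy-diene (metathesis product) | C1=CC(C)(C)C(OC(=S)Oc2ccccc2)[C@H]3C(O[Si](C)(C)C(C)(C)C)=CC(C)=C[C@@]3(C)[C@@H]1OC(=O)[C@H](C)CC | intermediate
20 | tricyclic silyl enol ether (C8 epimers) | C1=CC(C)(C)[C@@H]2[C@H]3C(O[Si](C)(C)C(C)(C)C)=CC(C)[C@@H]2[C@@]3(C)[C@@H]1OC(=O)[C@H](C)CC | intermediate
21 | tricyclic enone with C1=C2 alkene | C1=CC(C)(C)[C@@H]2[C@H]3C(=O)C=C(C)[C@@H]2[C@@]3(C)[C@@H]1OC(=O)[C@H](C)CC | intermediate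
22 | cis-diol (C1 epimer of 24) | O[C@H]1[C@@H](O)C(C)(C)[C@@H]2[C@H]3C(=O)C=C(C)[C@@H]2[C@@]3(C)[C@@H]1OC(=O)[C@H](C)CC | intermediate
23 | α-hydroxy ketone (C1=O) | O=C1[C@@H](O)C(C)(C)[C@@H]2[C@H]3C(=O)C=C(C)[C@@H]2[C@@]3(C)[C@@H]1OC(=O)[C@H](C)CC | intermediate
24 | trans-diol (target lacking the angeloyl group) | O[C@@H]1[C@@H](O)C(C)(C)[C@@H]2[C@H]3C(=O)C=C(C)[C@@H]2[C@@]3(C)[C@@H]1OC(=O)[C@H](C)CC | intermediate
25 | angelic anhydride, (Z)-2-methylbut-2-enoic anhydride | C/C=C(/C)C(=O)OC(=O)C(/C)=C\C | starting material
26 | CNP0202800.1 | C/C=C(/C)C(=O)O[C@@H]1[C@@H](O)C(C)(C)[C@@H]2[C@H]3C(=O)C=C(C)[C@@H]2[C@@]3(C)[C@@H]1OC(=O)[C@H](C)CC | target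

Total step count: 17. Longest linear sequence: 16 steps (steps 1 and 3 to 17; step 2 prepares the diene separately).

Steps most likely to fail

Step 12. The metathesis catalyst may be inhibited by the thiocarbonyl group or the electron-rich diene, and hydrogen transfer to the C4 radical may outrun the strained 4-exo closure, giving simple deoxygenation. The fallback separates and reorders the two ring closures with known operations, setting out from 14 and coming back at 20. Ring-closing metathesis of the sulfur-free carbinol 14 with second-generation Hoveyda–Grubbs catalyst should give the cycloheptenol F1. Thioacylation as in step 8 gives the thiocarbonate F2, HF·pyridine gives the C6 alcohol F3, and Dess–Martin oxidation gives the bicyclic enone F4. Silylation with TBSOTf and Et3N then gives 19 as an isolated compound, which is cyclised in a separate radical step with Bu3SnH and Et3B/air at room temperature to 20.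

Step 3. The β,β-disubstituted butenolide may be too unreactive for the thermal cycloaddition, so the diene may decompose or desilylate and regio- and facial control may erode at the temperature needed. The fallback replaces the pericyclic step by a stepwise ionic annulation from 3 and 5, coming back at 6. With Tf2NH (cat.) at −78 °C, the dienol silyl ether adds through C9 to C10 of the butenolide (vinylogous Mukaiyama–Michael addition), again anti to the menthyloxy group, and the resulting silyl ketene acetal closes onto the unsaturated aldehyde at C6 (intramolecular Mukaiyama aldol). No new isolated compound arises.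

Step 5. Facial control at the C11 aldehyde may be poor, and the basic Grignard reagent may enolise the C4 ketone and epimerise C5. The fallback sets C11 by reagent control, setting out from 11 (as its C11 epimer mixture) and coming back at 11. Dess–Martin oxidation gives the vinyl ketone F5, which is reduced with BH3·SMe2 and the (S)-Me-CBS oxazaborolidine (quaternary C10 branch taken as the large group) to the (R)-C11 alcohol.

Further compounds
F1 | step 12 | cycloheptenol from ring-closing metathesis of 14 (C4 carbinol, C6 silyl ether) | C1=CC(C)(C)C(O)[C@H]3[C@@H](O[Si](C(C)C)(C(C)C)C(C)C)C=C(C)C[C@@]3(C)[C@@H]1OC(=O)[C@H](C)CC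
F2 | step 12 | C4 O-phenyl thiocarbonate of F1 | C1=CC(C)(C)C(OC(=S)Oc2ccccc2)[C@H]3[C@@H](O[Si](C(C)C)(C(C)C)C(C)C)C=C(C)C[C@@]3(C)[C@@H]1OC(=O)[C@H](C)CC
F3 | step 12 | C6 allylic alcohol from F2 | C1=CC(C)(C)C(OC(=S)Oc2ccccc2)[C@H]3[C@@H](O)C=C(C)C[C@@]3(C)[C@@H]1OC(=O)[C@H](C)CC
F4 | step 12 | bicyclic enone thiocarbonate from F3 | C1=CC(C)(C)C(OC(=S)Oc2ccccc2)[C@H]3C(=O)C=C(C)C[C@@]3(C)[C@@H]1OC(=O)[C@H](C)CC
F0 | step 3 | none | none
F5 | step 5 | vinyl ketone from oxidation of 11 | C=CC(C)(C)C(=O)[C@H]1[C@@H](O[Si](C(C)C)(C(C)C)C(C)C)C=C(C)C[C@@]1(C)C(=O)C=C
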